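**Compound numbers used throughout:** 1 5-bromo-2-methoxyphenol; 2 its benzyl ether; 3 methyl (R)-glycidate; 4 aryl Grignard reagent; 5 methyl (R)-aryllactate; 6 (R)-aryllactic acid; 7 pivalaldehyde; 8 cis dioxolanone; 9 oxetan-3-one; 10 lithium enolate of 8; 11 oxetanol (substrate of the key step); 12 spiro tetralin (product of the key step); 13 methyl ester triol; 14 C7 phenol; 15 diacetate; 16 C1 acetate; 17 3-methoxyphenol; 18 its benzyl ether; 19 aryllithium; 20 borate; 21 2-(benzyloxy)-6-methoxyphenol; 22 arylated tetralin; 23 mono-benzyl plicatic acid; 24 plicatic acid.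

## Analysis of the target

Plicatic acid (24) is a 1-aryltetralin cyclolignan with aromatic ring A (C6 methoxy, C7 hydroxyl), saturated ring B (C1 to C4) and a 3,4-dihydroxy-5-methoxyphenyl ring C on C1; tetralin numbering is used throughout, with C9 the carboxyl carbon on C2 and C10 the hydroxymethyl carbon on C3. Ring B carries three contiguous stereocentres, C1 (S), C2 (S) and C3 (R) by the CIP rules. C2 and C3 are adjacent, fully substituted carbinol carbons whose hydroxyls O2 and O3 are trans, so C9 and C10 are trans as well, and the C1 aryl group is cis to O2 and C10 and trans to C9. Sensitive features are the ring C catechol (air oxidation, above all in base), the β-hydroxy acid C9–C2–C3–O3 (retro-aldol) and the γ-hydroxy acid formed by C9 and the C10 hydroxyl (lactonisation in acid). The difficulty lies in the two vicinal tetrasubstituted carbinols: neither carries a hydrogen, so no enolisation, reduction or epimerisation can correct them later, and C1 has to be set next to a quaternary carbon. The plan rests on C3, which bears a hydroxyl and two CH2 arms, C4 bound to ring A at C4a and C10 bound to oxygen. Tying the C10 oxygen back to C4 makes C3 the carbinol carbon of a symmetric oxetan-3-ol, and C4a is para to the C7 oxygen, so attack of ring A on that oxetane is electronically matched.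

## Retrosynthetic reasoning

**Unmasking, 24 to 22.** No skeletal bond is cut. 24 is traced through 23 to 22, in which C7 and C10 carry acetates, C9 is a methyl ester and ring C has one benzyl ether. Forward, the basic hydrolysis is done while ring C is still a mono-phenol (23), and the last step is a neutral hydrogenolysis, so the catechol never meets base.

**C1–C1′ bond, 22 to 16 and 21.** The cut is made here because C1 is para to the C6 methoxy group. A leaving group on C1 (the acetate of 16) ionises to a stabilised benzylic cation, and 21 is nucleophilic at the carbon para to its free hydroxyl, which gives exactly the substitution pattern of ring C. The gain is that ring C and the C1 stereocentre arrive in one late step, so all earlier intermediates stay small. The forward reaction must bring the aryl group to the face of C1 that is cis to O2. C2 is fully substituted, so the cation cannot eliminate, and the ester is the larger of the two C2 substituents.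

**C1–O bond and protecting-group exchange, 16 to 15 to 14 to 13.** Oxidising C1–H demands a distinction from C4–H. In 15 the C7 oxygen is an acetate and a poor donor, while the C6 methoxy group para to C1 remains a strong one, so hydride abstraction is directed to C1. This is why the C7 benzyl ether of 13, needed earlier as a donor, is exchanged by hydrogenolysis (14) and acetylation (15). The second acetate on C10 also blocks lactonisation onto C9.

**Acetal release, 13 to 12.** The C9–O bond of the dioxolanone is cut. Forward, methanolysis gives the methyl ester, frees O2 and removes 7. It is placed before the C1 chemistry because the tert-butyl group of 12 sits cis to C1.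

**C4–C4a bond, 12 to 11.** This is the central cut. It closes ring B and removes the C3 stereocentre at once, because in 11 the two arms C4 and C10 are the equivalent methylenes of an oxetane. It is preferred to a cut at C2–C3 or C1–C8a because it leaves an achiral oxetane and a simple benzyl group to be attached to C2. The forward step must make ring A attack one of two diastereotopic methylenes through its carbon para to the benzyloxy group, under the control of C2.

**C2–C3 bond, 11 to 8 and 9.** An aldol cut. Both partners are simple, the oxetanone 9 is symmetric, and the cis acetal of 8 lets the enolate add on one face only, so C2 is set absolutely. The forward step has to form a bond between two fully substituted carbons without retro-aldol.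

**Acetal and C1–C8a bond, 8 to 6 and 7, then 6 to 5 to 2 and 3, then 2 to 1.** The acetal 8 comes from the hydroxy acid 6 and 7. The acid 6 comes from its ester 5, and 5 is cut between the arene and its CH2 into the aryl bromide 2 (from phenol 1) and the epoxy ester 3. The stereocentre of 3 is bought and is not touched when the bond forms, so no asymmetric step is needed before the aldol.

**Ring C reagent, 21 to 18 to 17.** The hydroxyl of 21 is cut off. The position between the two alkoxy groups of 18 is the most acidic one, so metalation and oxidation place the oxygen without a regiochemical question, and 18 is the benzyl ether of 17.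

## Alternatives that were turned down

**Alternative 1:** Rings A and B are both taken apart, at C4a–C8a and C7–C8, back to the open-chain furan ynone A1, in which C2 and C3 are complete and held as an acetonide. Forward, the 4-methoxyfuran of A1 adds as a diene across the tethered ynone (intramolecular Diels–Alder reaction), the oxygen bridge opens, and aromatisation gives the 7-hydroxy-6-methoxy-1-tetralone A2.
- For: two rings and two C–C bonds form in one operation, and the oxygen pattern of ring A is fixed by the furan. The C1 ketone of A2 is a direct handle for ring C; on this point it is stronger than the chosen route, which has to oxidise a C1–H bond late (step 10).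
- Against: the cycloaddition sets no stereocentre, so the trans-diol on two fully substituted carbons must be built beforehand on a flexible chain, which is the hard part of the target. The acetonide has to span that trans-diol, a strained trans-fused dioxolane once ring B exists in A2. The 4-methoxyfuran unit of A1 is an acid-labile diene, and A1 needs a synthesis of its own. Ring C must then be added to the ketone of A2, flanked by quaternary C2 and its ester, and the tertiary benzylic oxygen removed with control of C1.
- Comparison: the chosen route takes ring A from a commodity arene, reaches 11 in five steps and lets the ring closure set C3.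

**Alternative 2:** The C2–C3 and O2–C10 bonds are cut, leading to the α-keto ester A3, which already carries ring C and C1 and has a 2-benzyloxyallyl group on ring A. Forward, irradiation starts a Paternò–Büchi reaction: the excited ketone oxygen adds to the terminal alkene carbon C10, and the biradical closes C2–C3, giving ring B together with a cis-fused oxetane in the oxetane-fused tetralin A4.
- For: both quaternary centres and ring B form at once. The four-membered ring of A4 can only be cis-fused, so O2 and C10 are cis and the diol trans by geometry. It sets two stereocentres where the chosen key step sets one, and it needs no late chemistry at C1; on these points it is stronger.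
- Against: the C1–H of A3 is α to the ketone and doubly benzylic, and A3, a 3,3-diarylpyruvate, should sit largely as its conjugated enol. That erases the C1 stereocentre, the only source of facial control, and the ketone chromophore with it. Excited A3 is also surrounded by five benzylic ether CH2 groups and three electron-rich rings, so hydrogen abstraction (Norrish type 2, photoreduction) and electron-transfer quenching compete. A3 in addition needs an asymmetric construction of a diarylmethine, and the oxetane of A4 must afterwards be opened at C10 by an oxygen nucleophile to release O2 and the hydroxymethyl group.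
- Comparison: the chosen key step is a ground-state, catalytic reaction, each stereocentre is set under separate control, and the substrate is far shorter to make.

**Alternative 3:** Only the C3–C10 bond is cut. The precursor is the dihydronaphthalene A5, a C3–C4 silyl enol ether whose O2 carries a bromomethyldimethylsilyl group. Forward, a tin hydride radical chain generates the silylmethyl radical, which adds 5-exo to C3; the benzylic C4 radical is reduced, giving the cis-fused oxasilolane A6, and a Tamao oxidation would then free the C10 hydroxyl.
- For: the five-membered ring of A6 can only form cis-fused, so C10 is delivered cis to O2 by geometry. This is more secure than the chosen key step, which relies on a conformational preference, and the conditions are neutral.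
- Against: it forms no ring of the skeleton and only one stereocentre, so the tetralin, C1, C2 and the C3 oxygen must all be in place first in A5. Silylation of the tertiary C2 hydroxyl between the C1 aryl group and the ester is hindered. The radical must bond to the fully substituted, oxygen-bearing end of the enol ether. Stoichiometric tin, the Tamao oxidation and removal of a tertiary silyl ether add steps.
- Comparison: the chosen step sets the same stereocentre while closing ring B, from a substrate made in five steps.

Key step: step 6

## Route

Remark: 16 is formed and used as a mixture of C1 epimers, because C1 becomes planar again in step 13. The tertiary hydroxyls are assumed to need no protection.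

Step 1
Reactants: 1 5-bromo-2-methoxyphenol
Product: 2 2-(benzyloxy)-4-bromo-1-methoxybenzene
Conditions: BnBr, K2CO3, DMF, rt
Reagents that add atoms: benzyl bromide BrCc1ccccc1
Why: Williamson ether synthesis on the phenoxide; the benzyl ether makes the future C7 oxygen a strong donor for step 6 and tolerates the organometallic steps.

Step 2
Reactants: 2 2-(benzyloxy)-4-bromo-1-methoxybenzene; 3 methyl (2R)-oxirane-2-carboxylate
Product: 5 methyl (2R)-3-[3-(benzyloxy)-4-methoxyphenyl]-2-hydroxypropanoate, via arylmagnesium bromide 4 (not isolated)
Conditions: Mg, THF, 40 °C; CuI (10 mol %), then 3, −40 → −20 °C; aq. NH4Cl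
Reagents that add atoms: none
Why: Grignard formation followed by copper-catalysed epoxide opening at the unsubstituted carbon; the stereocentre of 3 is not involved, so the R configuration is carried over, and the low temperature keeps the ester intact.

Step 3
Reactants: 5 methyl (2R)-3-[3-(benzyloxy)-4-methoxyphenyl]-2-hydroxypropanoate
Product: 6 (2R)-3-[3-(benzyloxy)-4-methoxyphenyl]-2-hydroxypropanoic acid
Conditions: LiOH·H2O, THF/H2O, 0 °C → rt; 1 M HCl
Reagents that add atoms: lithium hydroxide [Li+].[OH-]
Why: Saponification; an α-hydroxy carboxylate is not deprotonated at carbon under these conditions, so the stereocentre is retained.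

Step 4
Reactants: 6 (2R)-3-[3-(benzyloxy)-4-methoxyphenyl]-2-hydroxypropanoic acid; 7 pivalaldehyde
Product: 8 (2R,5R)-5-[3-(benzyloxy)-4-methoxybenzyl]-2-tert-butyl-1,3-dioxolan-4-one
Conditions: 7 (2 equiv), TsOH·H2O (5 mol %), pentane/CH2Cl2, reflux, water separator; crystallisation
Reagents that add atoms: none
Why: Acid-catalysed acetalisation with removal of water; the cis acetal (both substituents pseudoequatorial) is favoured and purified by crystallisation, so the acetal carbon (R) stores the chirality of C2 for the next step.

Step 5
Reactants: 8 (2R,5R)-5-[3-(benzyloxy)-4-methoxybenzyl]-2-tert-butyl-1,3-dioxolan-4-one; 9 oxetan-3-one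
Product: 11 (2R,5S)-5-[3-(benzyloxy)-4-methoxybenzyl]-2-tert-butyl-5-(3-hydroxyoxetan-3-yl)-1,3-dioxolan-4-one, via lithium enolate 10 (not isolated)
Conditions: LiN(iPr)2, THF, −78 °C; 9, −78 °C; AcOH, −78 °C
Reagents that add atoms: none
Why: Aldol addition of the dioxolanone enolate (self-regeneration of a stereocentre); the strained, highly electrophilic ketone is attacked on the enolate face anti to the tert-butyl group, which sets C2 (S). The cold acidic quench prevents retro-aldol.

Step 6
Reactants: 11 (2R,5S)-5-[3-(benzyloxy)-4-methoxybenzyl]-2-tert-butyl-5-(3-hydroxyoxetan-3-yl)-1,3-dioxolan-4-one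
Product: 12 spiro dioxolanone of (2S,3R)-7-(benzyloxy)-2,3-dihydroxy-3-(hydroxymethyl)-6-methoxy-1,2,3,4-tetrahydronaphthalene-2-carboxylic acid (pivalaldehyde acetal on O2 and C9; acetal carbon R; tert-butyl cis to C1)
Conditions: Sc(OTf)3 (10 mol %), 4 Å molecular sieves, CH2Cl2 (0.01 M), 0 °C → rt
Reagents that add atoms: none
Why: Sc(OTf)3 binds the oxetane oxygen, the most basic site of 11, and the ring A carbon para to the benzyloxy group attacks one ring methylene from the backside; loss of the proton from the arenium ion restores ring A and the scandium alkoxide is protonated to the C10 hydroxymethyl, so the catalyst turns over. The closest known reaction type is the Lewis-acid catalysed desymmetrising opening of 3-substituted oxetanes by a tethered nucleophile, combined with the Friedel–Crafts alkylation of electron-rich arenes by acid-activated strained ethers (epoxy-arene cyclisation). Ring B closes in the 6-exo-tet mode: the C4–O bond that breaks lies outside the new ring, and about 25 kcal/mol of oxetane strain drives the step. The new stereocentre C3 is controlled by C2: backside attack forces the spectator arm C10 to lie anti to the forming C4–C4a bond (equatorial in the chair-like transition state) and the C3 hydroxyl to be axial; at C2 the larger carbonyl carbon C9 then takes the equatorial and O2 the axial position, which places O3 anti to O2 (opposed C–O dipoles, hydrogen bond from O3–H to the lactone carbonyl) and gives the trans-diol, C3 (R). Three selectivities are needed: the choice of methylene (as above), attack through the carbon para and not ortho to the benzyloxy group (the ortho carbon is flanked by two substituents), and arene attack in preference to the lactone carbonyl oxygen, which is held in the plane of the dioxolanone, points away from the oxetane and is a poor donor as part of an acylal. No cation can form at C3, which has no aryl group and sits next to the electron-poor C2. High dilution suppresses intermolecular opening by the free tertiary hydroxyl.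

Step 7
Reactants: 12 spiro dioxolanone (product of step 6)
Product: 13 methyl (2S,3R)-7-(benzyloxy)-2,3-dihydroxy-3-(hydroxymethyl)-6-methoxy-1,2,3,4-tetrahydronaphthalene-2-carboxylate
Conditions: NaOMe (0.2 equiv), MeOH, 0 °C; AcOH
Reagents that add atoms: methanol CO
Why: Methanolysis of the acylal-type lactone; the hemiacetal on O2 collapses to pivalaldehyde and returns methoxide, so base is catalytic. This frees O2 and removes the tert-butyl group that would shield C1 in step 13; the low temperature and short contact avoid retro-aldol.

Step 8
Reactants: 13 methyl (2S,3R)-7-(benzyloxy)-2,3-dihydroxy-3-(hydroxymethyl)-6-methoxy-1,2,3,4-tetrahydronaphthalene-2-carboxylate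
Product: 14 methyl (2S,3R)-2,3,7-trihydroxy-3-(hydroxymethyl)-6-methoxy-1,2,3,4-tetrahydronaphthalene-2-carboxylate
Conditions: H2 (1 atm), Pd/C, EtOAc/MeOH, rt
Reagents that add atoms: none
Why: Hydrogenolysis of the aryl benzyl ether; the ring B methylenes carry no benzylic heteroatom and are untouched.

Step 9
Reactants: 14 methyl (2S,3R)-2,3,7-trihydroxy-3-(hydroxymethyl)-6-methoxy-1,2,3,4-tetrahydronaphthalene-2-carboxylate
Product: 15 methyl (2S,3R)-7-acetoxy-3-(acetoxymethyl)-2,3-dihydroxy-6-methoxy-1,2,3,4-tetrahydronaphthalene-2-carboxylate
Conditions: Ac2O (2.5 equiv), pyridine, 0 °C → rt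
Reagents that add atoms: acetic anhydride CC(=O)OC(C)=O
Why: Acetylation of the phenol and the primary alcohol; the two tertiary alcohols do not react without an acyl-transfer catalyst. The C7 acetate switches off the donor para to C4, and the C10 acetate blocks lactonisation.

Step 10
Reactants: 15 methyl (2S,3R)-7-acetoxy-3-(acetoxymethyl)-2,3-dihydroxy-6-methoxy-1,2,3,4-tetrahydronaphthalene-2-carboxylate
Product: 16 methyl (2S,3R)-1,7-diacetoxy-3-(acetoxymethyl)-2,3-dihydroxy-6-methoxy-1,2,3,4-tetrahydronaphthalene-2-carboxylate (both C1 epimers)
Conditions: DDQ (1.5 equiv), AcOH, 50 °C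
Reagents that add atoms: acetic acid CC(O)=O
Why: Benzylic acetoxylation by hydride abstraction with DDQ, a known reaction of alkyl groups para to a methoxy group; only C1 has a strong para donor, and the cation is trapped by the solvent. C2 has no hydrogen, so dehydrogenation to a naphthalene is impossible, and the acetoxy group slows a second oxidation.

Step 11
Reactants: 17 3-methoxyphenol
Product: 18 1-(benzyloxy)-3-methoxybenzene
Conditions: BnBr, K2CO3, DMF, rt
Reagents that add atoms: benzyl bromide BrCc1ccccc1
Why: Williamson ether synthesis; the benzyl group will mask the outer ring C oxygen until the last step.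

Step 12
Reactants: 18 1-(benzyloxy)-3-methoxybenzene
Product: 21 2-(benzyloxy)-6-methoxyphenol, via 2-lithio arene 19 (not isolated), via lithium aryltrimethoxyborate 20 (not isolated)
Conditions: n-BuLi, THF, 0 °C → rt; B(OMe)3, −78 °C → rt; AcOH, 30% H2O2, 0 °C → rt
Reagents that add atoms: hydrogen peroxide OO
Why: Directed ortho-metalation at the carbon between the two alkoxy groups, borylation and oxidation of the C–B bond to the phenol; the doubly activated position is lithiated faster than the benzylic CH2.

Step 13
Reactants: 16 methyl (2S,3R)-1,7-diacetoxy-3-(acetoxymethyl)-2,3-dihydroxy-6-methoxy-1,2,3,4-tetrahydronaphthalene-2-carboxylate; 21 2-(benzyloxy)-6-methoxyphenol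
Product: 22 methyl (1S,2S,3R)-7-acetoxy-3-(acetoxymethyl)-1-[3-(benzyloxy)-4-hydroxy-5-methoxyphenyl]-2,3-dihydroxy-6-methoxy-1,2,3,4-tetrahydronaphthalene-2-carboxylate
Conditions: 21 (3 equiv), Sc(OTf)3 (20 mol %), CH2Cl2/HFIP 9:1, −20 °C → rt
Reagents that add atoms: none
Why: Friedel–Crafts benzylation: the Lewis acid ionises the C1 acetate to the cation stabilised by the para methoxy group, and 21 attacks through the carbon para to its free hydroxyl. C1 should be set by approach anti to the methoxycarbonyl group, the larger C2 substituent (which prefers the pseudoaxial position next to the cation), that is on the face of the small C2 hydroxyl.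

Step 14
Reactants: 22 (product of step 13)
Product: 23 (1S,2S,3R)-1-[3-(benzyloxy)-4-hydroxy-5-methoxyphenyl]-2,3,7-trihydroxy-3-(hydroxymethyl)-6-methoxy-1,2,3,4-tetrahydronaphthalene-2-carboxylic acid
Conditions: LiOH (6 equiv), degassed THF/H2O, argon, 0 °C → rt; 1 M HCl to pH 3 at 0 °C
Reagents that add atoms: lithium hydroxide [Li+].[OH-]
Why: Saponification of the two acetates and of the α-hydroxy methyl ester; ring C is still a mono-phenol here, which limits air oxidation in base. Cold, mild acidification avoids lactonisation of C9 onto the C10 hydroxyl.

Step 15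
Reactants: 23 (product of step 14)
Product: 24 plicatic acid, (1S,2S,3R)-1-(3,4-dihydroxy-5-methoxyphenyl)-2,3,7-trihydroxy-3-(hydroxymethyl)-6-methoxy-1,2,3,4-tetrahydronaphthalene-2-carboxylic acid
Conditions: H2 (1 atm), Pd/C, MeOH, rt; filtration
Reagents that add atoms: none
Why: Hydrogenolysis of the last benzyl ether under neutral conditions; the diarylmethine C1–H bond has no heteroatom to cleave, and the product needs only filtration and evaporation.

## Compound list

1 | 5-bromo-2-methoxyphenol | COc1ccc(Br)cc1O | starting material
2 | 2-(benzyloxy)-4-bromo-1-methoxybenzene | COc1ccc(Br)cc1OCc1ccccc1 | intermediate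
3 | methyl (2R)-oxirane-2-carboxylate | COC(=O)[C@H]1CO1 | starting material
4 | [3-(benzyloxy)-4-methoxyphenyl]magnesium bromide | COc1ccc([Mg]Br)cc1OCc1ccccc1 | intermediate
5 | methyl (2R)-3-[3-(benzyloxy)-4-methoxyphenyl]-2-hydroxypropanoate | COC(=O)[C@H](O)Cc1ccc(OC)c(OCc2ccccc2)c1 | intermediate
6 | (2R)-3-[3-(benzyloxy)-4-methoxyphenyl]-2-hydroxypropanoic acid | OC(=O)[C@H](O)Cc1ccc(OC)c(OCc2ccccc2)c1 | intermediate
7 | pivalaldehyde | CC(C)(C)C=O | starting material
8 | (2R,5R)-5-[3-(benzyloxy)-4-methoxybenzyl]-2-tert-butyl-1,3-dioxolan-4-one | COc1ccc(C[C@H]2O[C@@H](C(C)(C)C)OC2=O)cc1OCc1ccccc1 | intermediate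
9 | oxetan-3-one | O=C1COC1 | starting material
10 | lithium enolate of 8 | [Li+].[O-]C1=C(Cc2ccc(OC)c(OCc3ccccc3)c2)O[C@@H](C(C)(C)C)O1 | intermediate
11 | (2R,5S)-5-[3-(benzyloxy)-4-methoxybenzyl]-2-tert-butyl-5-(3-hydroxyoxetan-3-yl)-1,3-dioxolan-4-one | COc1ccc(cc1OCc1ccccc1)C[C@@]1(C2(O)COC2)O[C@@H](C(C)(C)C)OC1=O | intermediate
12 | spiro dioxolanone (pivalaldehyde acetal, acetal carbon R) of (2S,3R)-7-(benzyloxy)-2,3-dihydroxy-3-(hydroxymethyl)-6-methoxy-1,2,3,4-tetrahydronaphthalene-2-carboxylic acid | COc1cc2c(cc1OCc1ccccc1)C[C@]1(O[C@@H](C(C)(C)C)OC1=O)[C@](O)(CO)C2 | intermediate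
13 | methyl (2S,3R)-7-(benzyloxy)-2,3-dihydroxy-3-(hydroxymethyl)-6-methoxy-1,2,3,4-tetrahydronaphthalene-2-carboxylate | COc1cc2c(cc1OCc1ccccc1)C[C@@](O)(C(=O)OC)[C@](O)(CO)C2 | intermediate
14 | methyl (2S,3R)-2,3,7-trihydroxy-3-(hydroxymethyl)-6-methoxy-1,2,3,4-tetrahydronaphthalene-2-carboxylate | COc1cc2c(cc1O)C[C@@](O)(C(=O)OC)[C@](O)(CO)C2 | intermediate
15 | methyl (2S,3R)-7-acetoxy-3-(acetoxymethyl)-2,3-dihydroxy-6-methoxy-1,2,3,4-tetrahydronaphthalene-2-carboxylate | COc1cc2c(cc1OC(C)=O)C[C@@](O)(C(=O)OC)[C@](O)(COC(C)=O)C2 | intermediate
16 | methyl (2S,3R)-1,7-diacetoxy-3-(acetoxymethyl)-2,3-dihydroxy-6-methoxy-1,2,3,4-tetrahydronaphthalene-2-carboxylate (C1 epimers) | COc1cc2c(cc1OC(C)=O)C(OC(C)=O)[C@@](O)(C(=O)OC)[C@](O)(COC(C)=O)C2 | intermediate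
17 | 3-methoxyphenol | COc1cccc(O)c1 | starting material
18 | 1-(benzyloxy)-3-methoxybenzene | COc1cccc(OCc2ccccc2)c1 | intermediate
19 | [2-(benzyloxy)-6-methoxyphenyl]lithium | [Li]c1c(OC)cccc1OCc1ccccc1 | intermediate
20 | lithium [2-(benzyloxy)-6-methoxyphenyl]trimethoxyborate | [Li+].CO[B-](OC)(OC)c1c(OC)cccc1OCc1ccccc1 | intermediate
21 | 2-(benzyloxy)-6-methoxyphenol | COc1cccc(OCc2ccccc2)c1O | intermediate
22 | methyl (1S,2S,3R)-7-acetoxy-3-(acetoxymethyl)-1-[3-(benzyloxy)-4-hydroxy-5-methoxyphenyl]-2,3-dihydroxy-6-methoxy-1,2,3,4-tetrahydronaphthalene-2-carboxylate | COc1cc2c(cc1OC(C)=O)[C@H](c1cc(OCc3ccccc3)c(O)c(OC)c1)[C@@](O)(C(=O)OC)[C@](O)(COC(C)=O)C2 | intermediate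
23 | (1S,2S,3R)-1-[3-(benzyloxy)-4-hydroxy-5-methoxyphenyl]-2,3,7-trihydroxy-3-(hydroxymethyl)-6-methoxy-1,2,3,4-tetrahydronaphthalene-2-carboxylic acid | COc1cc2c(cc1O)[C@H](c1cc(OCc3ccccc3)c(O)c(OC)c1)[C@@](O)(C(=O)O)[C@](O)(CO)C2 | intermediate
24 | plicatic acid | COc1cc2c(cc1O)[C@H](c1cc(O)c(O)c(OC)c1)[C@@](O)(C(=O)O)[C@](O)(CO)C2 | target

## Step count and least certain steps

Total: 15 steps. Longest linear sequence: 13 steps (steps 1 to 10 and 13 to 15); the two-step branch (steps 11 and 12) supplies 21.

**Step 6 (key step).** Two processes are most likely to interfere. The first is attack of the lactone carbonyl oxygen on the activated oxetane with loss of pivalaldehyde, because an alkoxybenzene is only a moderate π-nucleophile towards an unactivated primary carbon. The second is attack on the wrong methylene, if the conformational bias from C2 is weaker than estimated. Fallback, from 11 back to the route at 13: it makes the oxygen attack the productive step and closes ring B through a carbonyl group. LiOH in aqueous THF hydrolyses the dioxolanone of 11 to the oxetane hydroxy acid F1, which is not isolated; on acidification its carboxyl group opens the oxetane at one methylene (a known behaviour of oxetane acids) and gives the γ-lactone triol F2. The two arm isomers of this lactone can interconvert by transacylation, so the isomer with the benzyl group trans to the free hydroxymethyl group should prevail. TEMPO and PhI(OAc)2 then oxidise the primary alcohol to the non-enolisable hydroxy aldehyde F3. TFA and Et3SiH in CH2Cl2 effect Friedel–Crafts hydroxyalkylation para to the benzyloxy group, which forms the benzylic alcohol F4 in the flask, and ionic reduction of that alcohol gives the tetralin lactone F5. NaOMe in MeOH finally opens the strained trans-fused lactone to 13.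

**Step 13.** Facial selectivity at C1 may be poor, because the two half-chair forms of the cation (ester pseudoaxial or O2 pseudoaxial) lead to opposite faces and each meets a 1,3-diaxial contact with a C3 substituent. A 1,2-shift from C2 to the cation is a further risk. Fallback, from 16 back to 22: if the arylation of step 13 gives mainly the C1 epimer F6, the same facial bias is used for hydride instead of aryl. DDQ in CH2Cl2 oxidises the para-hydroxyaryl methine of the epimer to the para-quinone methide F7, and Et3SiH with TFA at −40 °C delivers hydride to C1 from the face the aryl group had preferred, which gives 22.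

**Step 10.** Hydride abstraction may be slow, because C1 lies next to the electron-poor C2 and ring A carries an acetate; forcing conditions risk oxidation at C4 or of the product. Fallback, from 15 back to 22: hydrogen-atom abstraction replaces hydride abstraction. NBS with AIBN in PhCF3 at 80 °C gives the C1 bromide F8 (the electrophilic bromine atom prefers the C–H para to methoxy), and AgOTf at −40 °C with 21 converts this bromide directly to 22.

**Step 5.** Retro-aldol of the congested lithium aldolate and decomposition of the enolate on warming may limit conversion. Fallback, from 8 back to 11: a Mukaiyama aldol traps the adduct irreversibly. LiN(iPr)2 then TMSCl gives the silyl ketene acetal F9; 9 with BF3·OEt2 in CH2Cl2 at −78 °C gives the silyl ether F10, again by attack anti to the tert-butyl group; citric acid in MeOH removes the silyl group to give 11.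

## Further compounds

F1 | step 6 | (2S)-3-[3-(benzyloxy)-4-methoxyphenyl]-2-hydroxy-2-(3-hydroxyoxetan-3-yl)propanoic acid | COc1ccc(cc1OCc1ccccc1)C[C@@](O)(C(=O)O)C1(O)COC1
F2 | step 6 | γ-lactone of C9 onto C10 with free C4 hydroxymethyl: (3S,4R)-3-[3-(benzyloxy)-4-methoxybenzyl]-3,4-dihydroxy-4-(hydroxymethyl)oxolan-2-one | COc1ccc(cc1OCc1ccccc1)C[C@@]1(O)C(=O)OC[C@]1(O)CO
F3 | step 6 | aldehyde from F2 (C4 as CHO; C2 S and C3 R in target numbering) | COc1ccc(cc1OCc1ccccc1)C[C@@]1(O)C(=O)OC[C@]1(O)C=O
F4 | step 6 | 7-(benzyloxy)-2,3,4-trihydroxy-6-methoxytetralin with trans-fused γ-lactone between C9 and the C10 oxygen (C2 and C3 as in the target; C4 epimers) | COc1cc2c(cc1OCc1ccccc1)C[C@@]1(O)C(=O)OC[C@]1(O)C2O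
F5 | step 6 | tetralin with trans-fused C9–O–C10 γ-lactone: 7-benzyloxy-2,3-dihydroxy-6-methoxytetralin (2S,3R) lactonised between C9 and the C10 oxygen | COc1cc2c(cc1OCc1ccccc1)C[C@@]1(O)C(=O)OC[C@]1(O)C2
F6 | step 13 | C1 epimer of 22 (1R,2S,3R) | COc1cc2c(cc1OC(C)=O)[C@@H](c1cc(OCc3ccccc3)c(O)c(OC)c1)[C@@](O)(C(=O)OC)[C@](O)(COC(C)=O)C2
F7 | step 13 | para-quinone methide from F6 (C1 doubly bonded to the quinoid ring C) | COc1cc2c(cc1OC(C)=O)C(=C1C=C(OCc3ccccc3)C(=O)C(OC)=C1)[C@@](O)(C(=O)OC)[C@](O)(COC(C)=O)C2
F8 | step 10 | C1 bromide of 15 (C1 epimers) | COc1cc2c(cc1OC(C)=O)C(Br)[C@@](O)(C(=O)OC)[C@](O)(COC(C)=O)C2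
F9 | step 5 | trimethylsilyl ketene acetal of 8 | C[Si](C)(C)OC1=C(Cc2ccc(OC)c(OCc3ccccc3)c2)O[C@@H](C(C)(C)C)O1
F10 | step 5 | trimethylsilyl ether of 11 | COc1ccc(cc1OCc1ccccc1)C[C@@]1(C2(O[Si](C)(C)C)COC2)O[C@@H](C(C)(C)C)OC1=O
A1 | alternative 1 | methyl 5-[(benzyloxy)methyl]-5-[(4-methoxyfuran-2-yl)methyl]-2,2-dimethyl-4-propioloyl-1,3-dioxolane-4-carboxylate (ester and benzyloxymethyl trans) | C#CC(=O)[C@]1(C(=O)OC)OC(C)(C)O[C@@]1(COCc2ccccc2)Cc1cc(OC)co1
A2 | alternative 1 | 7-hydroxy-6-methoxy-1-tetralone with C2 and C3 as in the target, acetonide on O2 and O3, C10 benzyl ether | COc1cc2c(cc1O)C(=O)[C@]1(C(=O)OC)OC(C)(C)O[C@@]1(COCc3ccccc3)C2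
A3 | alternative 2 | methyl (3S)-3-{5-(benzyloxy)-2-[2-(benzyloxy)prop-2-en-1-yl]-4-methoxyphenyl}-3-[3,4-bis(benzyloxy)-5-methoxyphenyl]-2-oxopropanoate | COc1cc(CC(=C)OCc2ccccc2)c(cc1OCc1ccccc1)[C@H](c1cc(OCc3ccccc3)c(OCc3ccccc3)c(OC)c1)C(=O)C(=O)OC
A4 | alternative 2 | oxetane-fused tetralin (O2–C10 oxetane, O3 benzyl ether) with C1, C2 and C3 as in the target | COc1cc2c(cc1OCc1ccccc1)[C@H](c1cc(OCc3ccccc3)c(OCc3ccccc3)c(OC)c1)[C@]3(C(=O)OC)OC[C@]3(OCc4ccccc4)C2
A5 | alternative 3 | methyl (1S,2S)-7-(benzyloxy)-1-[3,4-bis(benzyloxy)-5-methoxyphenyl]-2-{[(bromomethyl)dimethylsilyl]oxy}-3-[(tert-butyldimethylsilyl)oxy]-6-methoxy-1,2-dihydronaphthalene-2-carboxylate | COc1cc2c(cc1OCc1ccccc1)[C@H](c1cc(OCc3ccccc3)c(OCc3ccccc3)c(OC)c1)[C@@](O[Si](C)(C)CBr)(C(=O)OC)C(O[Si](C)(C)C(C)(C)C)=C2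
A6 | alternative 3 | oxasilolane-fused tetralin (O2–Si–C10 ring, O3 tert-butyldimethylsilyl ether) with C1, C2 and C3 as in the target | COc1cc2c(cc1OCc1ccccc1)[C@H](c1cc(OCc3ccccc3)c(OCc3ccccc3)c(OC)c1)[C@]3(C(=O)OC)O[Si](C)(C)C[C@]3(O[Si](C)(C)C(C)(C)C)C2
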